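The synthesis rests on cutting the two ring ether bonds, O1–C2 and O1'–C2'. The feature exploited is the 4-hydroxyphenyl group on each of these carbons. Loss of a benzylic leaving group from C2 or C2' turns that aryl ring into a para-quinone methide. Its electrophilic terminus lies one five-membered transition state away from the phenol oxygen on C7a or C7a'. A single fluoride treatment frees nine phenols, expels two acetates, closes both dihydrofuran rings and places C2 and C2' trans to the preset centres C3 and C3'. The precursor is an open-chain, ninefold silylated bis(1,2,2-triarylethyl acetate) in which only C3 (S) and C3' (R) are defined.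

Key step: step 17

**Conventions.** Unprimed atoms belong to the styryl-bearing dihydrobenzofuran, whose benzo ring is ring A. Primed atoms belong to the 7'-hydroxy dihydrobenzofuran, whose benzo ring is ring C. Ring E is the 3,5-dihydroxyphenyl group on C3'. TBS = tert-butyldimethylsilyl, TIPS = triisopropylsilyl. Ph-bod* = 2,5-diphenylbicyclo[2.2.2]octa-2,5-diene.

**Structure check.** The target string reads 2S,3S,2'R,3'R, with both five-membered rings trans. The open-chain precursor therefore needs C3 = S and C3' = R. No change of connectivity or configuration was found necessary.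

**Assumption 1.** The sense of induction of the diene ligands is taken from their behaviour with acyclic E-configured acceptors, so (S,S)-Ph-bod* should deliver aryl to the Re face of the nitroalkene β-carbon. This should be verified on the first arylation product. If the sense is opposite, the two antipodes are simply exchanged.

**Assumption 2.** 4-(tert-Butyldimethylsilyloxy)styrene is taken as a commercial monomer.

**Design decisions** (same disconnection throughout):
- **Trigger order.** The two phenols para to the carbinol carbons carry TIPS and the other seven carry TBS. With nine equal groups the exposed para silyl ethers would fall first and release quinone methides while the crowded oxygens on C7a and C7a' were still capped.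
- **No isolated aldehyde.** 2,2-Diarylacetaldehydes enolise very easily, which would erase C3 and C3'. Each nitromethyl group therefore goes to the acid, then the methyl ester, then through a one-pot reduction/aryl addition.
- **Two-directional elaboration.** Both side chains are carried forward together, so no benzylic acetate has to survive an aryl-metal reagent.
- **Late styryl arm.** The nitrite oxidation passes through nitrile oxides, which would add to an ortho-styryl double bond. Bromine is also the smaller ortho neighbour in the second arylation.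
- **Roles in the second arylation.** Ring A is the nitroalkene and ring C the boron partner, because a boron derivative of ring A would have two ortho substituents. With these roles C3' needs Re attack and C3 needs Si attack, hence antipodal ligands.

## Route

Step 1
Reactants: 1 bromoresorcinol (5-bromobenzene-1,3-diol)
Product: 2 bis-TBS ether of bromoresorcinol (1-bromo-3,5-bis(TBSO)benzene)
Conditions: TBSCl (2.3 equiv), imidazole (3 equiv), DMF, rt
Reagents that add atoms: tert-butyldimethylsilyl chloride CC(C)(C)[Si](C)(C)Cl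
Why: Imidazole-promoted O-silylation of the two phenols, the only reactive sites present.

Step 2
Reactants: 2 bis-TBS ether of bromoresorcinol
Product: 5 ring E boronic acid ([3,5-bis(TBSO)phenyl]boronic acid), via aryllithium 3 (not isolated), via lithium arylborate 4 (not isolated)
Conditions: n-BuLi (1.05 equiv), THF, −78 °C; B(Oi-Pr)3 (1.5 equiv), −78 °C → rt; 1 M HCl (brief), 0 °C
Reagents that add atoms: triisopropyl borate CC(C)OB(OC(C)C)OC(C)C; water O
Why: Bromine–lithium exchange outruns any attack on the aryl silyl ethers at −78 °C, the meta arrangement rules out silyl migration to carbon, and borate trapping with mild hydrolysis is the classical arylboronic acid synthesis.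

Step 3
Reactants: 6 bromocatechol aldehyde (5-bromo-2,3-dihydroxybenzaldehyde); 7 nitromethane
Product: 8 ring C nitrostyrene with free catechol ((E)-5-bromo-3-(2-nitrovinyl)benzene-1,2-diol)
Conditions: MeNO2 (10 equiv), NH4OAc (1 equiv), AcOH, 100 °C
Reagents that add atoms: none
Why: Henry condensation under ammonium acetate catalysis runs through the iminium ion and dehydrates in situ to the conjugated E-nitroalkene, and it is done on the free catechol so that no silyl ether meets hot acetic acid.

Step 4
Reactants: 8 ring C nitrostyrene with free catechol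
Product: 9 silylated ring C nitrostyrene ((E)-5-bromo-1-(2-nitrovinyl)-2,3-bis(TBSO)benzene)
Conditions: TBSOTf (2.4 equiv), 2,6-lutidine (3 equiv), CH2Cl2, −20 → 0 °C
Reagents that add atoms: tert-butyldimethylsilyl triflate CC(C)(C)[Si](C)(C)OS(=O)(=O)C(F)(F)F
Why: The silyl triflate with a hindered, non-nucleophilic base silylates even the flanked phenol quickly and avoids nucleophilic amines that would add to the nitroalkene.

Step 5
Reactants: 9 silylated ring C nitrostyrene; 5 ring E boronic acid (1.6 equiv)
Product: 10 (R)-diarylnitroethane ((R)-1-[5-bromo-2,3-bis(TBSO)phenyl]-1-[3,5-bis(TBSO)phenyl]-2-nitroethane; the stereocentre is C3')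
Conditions: [RhCl(C2H4)2]2 (2.5 mol %), (S,S)-Ph-bod* (5.5 mol %), KOH (10 mol %), dioxane/H2O 10:1, 35 °C
Reagents that add atoms: none
Why: Hayashi–Miyaura asymmetric conjugate arylation of a β-nitrostyrene, in which the aryl–rhodium species held by the C2-symmetric diene inserts the alkene from the Re face of the β-carbon and so sets C3' as R, water protonates the nitronate, the aryl bromide is inert to monovalent rhodium, and the near-neutral medium spares the activated silyl ethers.

Step 6
Reactants: 10 (R)-diarylnitroethane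
Product: 11 ring C pinacol boronate (10 with Bpin in place of Br at C5'; C3' = R)
Conditions: B2pin2 (1.2 equiv), Pd(dppf)Cl2 (4 mol %), KOAc (3 equiv), dioxane, 85 °C
Reagents that add atoms: bis(pinacolato)diboron CC1(C)OB(OC1(C)C)B1OC(C)(C)C(C)(C)O1
Why: Miyaura borylation, in which zerovalent palladium inserts into the only C–Br bond while potassium acetate is too weak to build up nitronate and cannot touch C3', which is β to the nitro group.

Step 7
Reactants: 1 bromoresorcinol
Product: 13 ring A aldehyde (2-bromo-4,6-dihydroxybenzaldehyde), via iminium chloride 12 (not isolated)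
Conditions: POCl3 (1.2 equiv), DMF (1.5 equiv), MeCN, 0 °C → rt; then H2O, 50 °C
Reagents that add atoms: N,N-dimethylformamide CN(C)C=O; water O
Why: Vilsmeier–Haack formylation takes the resorcinol position that is ortho to one hydroxyl and para to the other rather than the crowded site between both hydroxyls, as with 5-alkylresorcinols, and hydrolysis of the iminium salt gives the aldehyde.

Step 8
Reactants: 13 ring A aldehyde; 7 nitromethane
Product: 14 ring A nitrostyrene with free phenols ((E)-5-bromo-4-(2-nitrovinyl)benzene-1,3-diol)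
Conditions: MeNO2 (10 equiv), NH4OAc (1 equiv), AcOH, 100 °C
Reagents that add atoms: none
Why: Henry condensation as in step 3, again run before silylation, with dehydration giving the E-nitroalkene.

Step 9
Reactants: 14 ring A nitrostyrene with free phenols
Product: 15 silylated ring A nitrostyrene ((E)-1-bromo-2-(2-nitrovinyl)-3,5-bis(TBSO)benzene)
Conditions: TBSOTf (2.4 equiv), 2,6-lutidine (3 equiv), CH2Cl2, −20 → 0 °C
Reagents that add atoms: tert-butyldimethylsilyl triflate CC(C)(C)[Si](C)(C)OS(=O)(=O)C(F)(F)F
Why: Same fast, non-nucleophilic O-silylation as in step 4.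

Step 10
Reactants: 11 ring C pinacol boronate; 15 silylated ring A nitrostyrene (1.5 equiv)
Product: 16 bis(nitromethyl) compound ((S)-1-[2-bromo-4,6-bis(TBSO)phenyl]-1-{3,4-bis(TBSO)-5-[(R)-1-(3,5-bis(TBSO)phenyl)-2-nitroethyl]phenyl}-2-nitroethane; C3 = S, C3' = R)
Conditions: [RhCl(C2H4)2]2 (5 mol %), (R,R)-Ph-bod* (11 mol %), KOH (20 mol %), dioxane/H2O 10:1, 50 °C
Reagents that add atoms: none
Why: Second Hayashi–Miyaura arylation, now with the antipodal diene so that the ring C aryl–rhodium species adds to the Si face of the β-carbon and sets C3 as S under catalyst control, the boron-bearing C5' having no ortho substituent, and any minor enantiomer of 11 is carried into a separable diastereomer.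

Step 11
Reactants: 16 bis(nitromethyl) compound
Product: 18 diacid (both CH2NO2 groups of 16 replaced by CO2H; C3 = S, C3' = R), via bis(nitrile oxide) 17 (not isolated)
Conditions: NaNO2 (6 equiv), AcOH (20 equiv), DMSO/THF 2:1, 35 °C, argon
Reagents that add atoms: sodium nitrite [Na+].[O-]N=O; water O
Why: Nitrite-mediated oxidative Nef-type conversion of primary nitroalkanes into carboxylic acids (nitrosation, loss of nitrous acid to the nitrile oxide, nitrite addition and hydrolysis) runs in weakly acidic medium, a setting known to preserve stereocentres next to the nitromethyl carbon, and no alkene is present yet to trap the nitrile oxides.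

Step 12
Reactants: 18 diacid
Product: 19 dimethyl ester (C3 = S, C3' = R)
Conditions: TMSCHN2 (2.5 equiv), toluene/MeOH 4:1, 0 °C
Reagents that add atoms: trimethylsilyldiazomethane C[Si](C)(C)C=[N+]=[N-]
Why: Esterification with a diazoalkane is a neutral proton-transfer and alkylation sequence, so the acidic C3–H and C3'–H never meet a base.

Step 13
Reactants: 20 bromophenol (4-bromophenol)
Product: 21 TIPS ether of bromophenol ((4-bromophenoxy)triisopropylsilane)
Conditions: TIPSCl (1.1 equiv), imidazole (2 equiv), DMF, rt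
Reagents that add atoms: triisopropylsilyl chloride CC(C)[Si](Cl)(C(C)C)C(C)C
Why: Standard phenol silylation, with TIPS chosen so that this oxygen is the last to be unmasked in step 17.

Step 14
Reactants: 19 dimethyl ester; 21 TIPS ether of bromophenol (6 equiv)
Product: 25 bis(carbinol) (each CO2Me of 19 replaced by CH(OH)[4-(TIPSO)phenyl]; C3 = S, C3' = R, mixture at C2 and C2'), via Grignard reagent 22 (not isolated), via bis(aluminium hemiacetal) 23 (not isolated), via dialdehyde 24 (not isolated)
Conditions: (a) 21, Mg, THF, 40 °C; (b) 19, i-Bu2AlH (2.2 equiv), toluene, −78 °C; (c) solution of 22 added at −78 °C, then → 0 °C; cold aq. potassium sodium tartrate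
Reagents that add atoms: none
Why: One-pot ester reduction and Grignard addition, in which i-Bu2AlH stops at the tetrahedral aluminium hemiacetal at −78 °C and the enolisable aldehyde is released only in the presence of excess aryl Grignard reagent, so 1,2-addition captures it before it can racemise (an enolate would return aldehyde, not product), while the new carbinol configuration is irrelevant and the cold quench limits silyl migration.

Step 15
Reactants: 25 bis(carbinol)
Product: 26 bromo bis(acetate) (both carbinols of 25 acetylated)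
Conditions: Ac2O (6 equiv), DMAP (0.2 equiv), pyridine/CH2Cl2, 0 °C → rt; chromatography on Et3N-deactivated silica
Reagents that add atoms: acetic anhydride CC(=O)OC(C)=O
Why: DMAP-catalysed acylation of the two secondary alcohols under basic conditions, which avoids ionisation of the electron-rich benzylic positions.

Step 16
Reactants: 26 bromo bis(acetate); 27 silyloxystyrene (4-(TBSO)styrene, 2 equiv)
Product: 28 open-chain cyclisation precursor (E-stilbene; seven TBS ethers, two TIPS ethers on the aryl groups at C2 and C2', two acetates; C3 = S, C3' = R, either epimer at C2 and C2')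
Conditions: Pd2(dba)3 (2.5 mol %), P(t-Bu)3·HBF4 (6 mol %), Cy2NMe (1.5 equiv), dioxane, rt → 45 °C
Reagents that add atoms: none
Why: Mizoroki–Heck reaction with the bulky, electron-rich Pd/P(t-Bu)3 catalyst, which couples ortho-substituted aryl bromides near room temperature, gives the E-stilbene by syn insertion at the terminal carbon and syn β-hydride elimination, and the amine base touches neither acetates, silyl ethers nor the non-acidic C3 and C3' centres.

Step 17
Reactants: 28 open-chain cyclisation precursor
Product: 31 target CNP0172909.1 (2S,3S,2'R,3'R), via heptaphenol 29 (not isolated), via bis(quinone methide) 30 (not isolated)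
Conditions: TBAF (1 M in THF, 12 equiv), degassed THF (0.005 M), argon, −40 → 0 °C; then AcOH (12 equiv), aq. NaH2PO4/Na2HPO4 (pH 6); extraction and chromatography under argon
Reagents that add atoms: none
Why: Fluoride removes the seven TBS groups first and the two bulkier TIPS groups last, so each 4-oxidophenyl carbinol acetate loses acetate by 1,6-elimination to a para-quinone methide only when the phenoxides on C7a and C7a' are already free. The closest known reaction type is fluoride- or base-induced para-quinone methide generation from 4-silyloxybenzyl esters followed by intramolecular oxa-1,6-addition of an ortho phenol, the established entry to trans-2-aryl-2,3-dihydrobenzofurans, here run at two insulated sites in one flask. O1–C2 and O1'–C2' each form by 5-exo-trig attack of phenoxide oxygen on the exocyclic quinone methide carbon, and rearomatisation of the oxidophenyl ring drives both closures. C2 is controlled by C3 and C2' by C3': in the reactive conformer the C3–H or C3'–H bond eclipses the quinone methide plane to relieve allylic 1,3-strain and oxygen adds to the face that puts the two aryl groups trans, while any cis ring can reopen by retro-addition in the basic medium and reclose to the less strained trans ring, so the carbinol configuration of 28 does not matter. The step needs selectivity among the oxygen nucleophiles and against proton loss from C3 or C3' or carbon attack by the stilbene: only the oxygens on C7a and C7a' reach the electrophilic carbons through a five-membered transition state, the C7' oxygen is meta to C3a' and geometrically excluded, and the late trigger, low temperature and high dilution keep the quinone methide lifetime short. The opposite absolute senses of the two rings are simply inherited from C3 (S) and C3' (R).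

## Compound list

1 | 5-bromoresorcinol | Oc1cc(O)cc(Br)c1 | starting material
2 | 1-bromo-3,5-bis(TBSO)benzene | Brc1cc(O[Si](C)(C)C(C)(C)C)cc(O[Si](C)(C)C(C)(C)C)c1 | intermediate
3 | 3,5-bis(TBSO)phenyllithium | [Li]c1cc(O[Si](C)(C)C(C)(C)C)cc(O[Si](C)(C)C(C)(C)C)c1 | intermediate
4 | lithium [3,5-bis(TBSO)phenyl]triisopropoxyborate | [Li+].CC(C)O[B-](OC(C)C)(OC(C)C)c1cc(O[Si](C)(C)C(C)(C)C)cc(O[Si](C)(C)C(C)(C)C)c1 | intermediate
5 | [3,5-bis(TBSO)phenyl]boronic acid | OB(O)c1cc(O[Si](C)(C)C(C)(C)C)cc(O[Si](C)(C)C(C)(C)C)c1 | intermediate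
6 | 5-bromo-2,3-dihydroxybenzaldehyde | O=Cc1cc(Br)cc(O)c1O | starting material
7 | nitromethane | C[N+](=O)[O-] | starting material
8 | (E)-5-bromo-3-(2-nitrovinyl)benzene-1,2-diol | O=[N+]([O-])/C=C/c1cc(Br)cc(O)c1O | intermediate
9 | (E)-5-bromo-1-(2-nitrovinyl)-2,3-bis(TBSO)benzene | O=[N+]([O-])/C=C/c1cc(Br)cc(O[Si](C)(C)C(C)(C)C)c1O[Si](C)(C)C(C)(C)C | intermediate
10 | (R)-1-[5-bromo-2,3-bis(TBSO)phenyl]-1-[3,5-bis(TBSO)phenyl]-2-nitroethane | Brc1cc(O[Si](C)(C)C(C)(C)C)c(O[Si](C)(C)C(C)(C)C)c(c1)[C@@H](c1cc(O[Si](C)(C)C(C)(C)C)cc(O[Si](C)(C)C(C)(C)C)c1)C[N+](=O)[O-] | intermediate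
11 | pinacol boronate of 10 (Bpin at C5', C3' = R) | CC1(C)OB(OC1(C)C)c1cc(O[Si](C)(C)C(C)(C)C)c(O[Si](C)(C)C(C)(C)C)c(c1)[C@@H](c1cc(O[Si](C)(C)C(C)(C)C)cc(O[Si](C)(C)C(C)(C)C)c1)C[N+](=O)[O-] | intermediate
12 | (2-bromo-4,6-dihydroxybenzylidene)dimethyliminium chloride | C[N+](C)=Cc1c(Br)cc(O)cc1O.[Cl-] | intermediate
13 | 2-bromo-4,6-dihydroxybenzaldehyde | O=Cc1c(Br)cc(O)cc1O | intermediate
14 | (E)-5-bromo-4-(2-nitrovinyl)benzene-1,3-diol | O=[N+]([O-])/C=C/c1c(Br)cc(O)cc1O | intermediate
15 | (E)-1-bromo-2-(2-nitrovinyl)-3,5-bis(TBSO)benzene | O=[N+]([O-])/C=C/c1c(Br)cc(O[Si](C)(C)C(C)(C)C)cc1O[Si](C)(C)C(C)(C)C | intermediate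
16 | bis(nitromethyl) compound, C3 = S, C3' = R | Brc1cc(O[Si](C)(C)C(C)(C)C)cc(O[Si](C)(C)C(C)(C)C)c1[C@H](c1cc(O[Si](C)(C)C(C)(C)C)c(O[Si](C)(C)C(C)(C)C)c(c1)[C@@H](c1cc(O[Si](C)(C)C(C)(C)C)cc(O[Si](C)(C)C(C)(C)C)c1)C[N+](=O)[O-])C[N+](=O)[O-] | intermediate
17 | bis(nitrile oxide), C3 = S, C3' = R | Brc1cc(O[Si](C)(C)C(C)(C)C)cc(O[Si](C)(C)C(C)(C)C)c1[C@H](c1cc(O[Si](C)(C)C(C)(C)C)c(O[Si](C)(C)C(C)(C)C)c(c1)[C@@H](c1cc(O[Si](C)(C)C(C)(C)C)cc(O[Si](C)(C)C(C)(C)C)c1)C#[N+][O-])C#[N+][O-] | intermediate
18 | diacid, C3 = S, C3' = R | Brc1cc(O[Si](C)(C)C(C)(C)C)cc(O[Si](C)(C)C(C)(C)C)c1[C@H](c1cc(O[Si](C)(C)C(C)(C)C)c(O[Si](C)(C)C(C)(C)C)c(c1)[C@@H](c1cc(O[Si](C)(C)C(C)(C)C)cc(O[Si](C)(C)C(C)(C)C)c1)C(=O)O)C(=O)O | intermediate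
19 | dimethyl ester, C3 = S, C3' = R | Brc1cc(O[Si](C)(C)C(C)(C)C)cc(O[Si](C)(C)C(C)(C)C)c1[C@H](c1cc(O[Si](C)(C)C(C)(C)C)c(O[Si](C)(C)C(C)(C)C)c(c1)[C@@H](c1cc(O[Si](C)(C)C(C)(C)C)cc(O[Si](C)(C)C(C)(C)C)c1)C(=O)OC)C(=O)OC | intermediate
20 | 4-bromophenol | Oc1ccc(Br)cc1 | starting material
21 | (4-bromophenoxy)triisopropylsilane | CC(C)[Si](Oc1ccc(Br)cc1)(C(C)C)C(C)C | intermediate
22 | 4-(TIPSO)phenylmagnesium bromide | CC(C)[Si](Oc1ccc([Mg]Br)cc1)(C(C)C)C(C)C | intermediate
23 | bis(diisobutylaluminium methyl hemiacetal), C3 = S, C3' = R | Brc1cc(O[Si](C)(C)C(C)(C)C)cc(O[Si](C)(C)C(C)(C)C)c1[C@H](c1cc(O[Si](C)(C)C(C)(C)C)c(O[Si](C)(C)C(C)(C)C)c(c1)[C@@H](c1cc(O[Si](C)(C)C(C)(C)C)cc(O[Si](C)(C)C(C)(C)C)c1)C(OC)O[Al](CC(C)C)CC(C)C)C(OC)O[Al](CC(C)C)CC(C)C | intermediate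
24 | dialdehyde, C3 = S, C3' = R | Brc1cc(O[Si](C)(C)C(C)(C)C)cc(O[Si](C)(C)C(C)(C)C)c1[C@H](c1cc(O[Si](C)(C)C(C)(C)C)c(O[Si](C)(C)C(C)(C)C)c(c1)[C@@H](c1cc(O[Si](C)(C)C(C)(C)C)cc(O[Si](C)(C)C(C)(C)C)c1)C=O)C=O | intermediate
25 | bis(carbinol), C3 = S, C3' = R, C2 and C2' unassigned | Brc1cc(O[Si](C)(C)C(C)(C)C)cc(O[Si](C)(C)C(C)(C)C)c1[C@H](c1cc(O[Si](C)(C)C(C)(C)C)c(O[Si](C)(C)C(C)(C)C)c(c1)[C@@H](c1cc(O[Si](C)(C)C(C)(C)C)cc(O[Si](C)(C)C(C)(C)C)c1)C(O)c1ccc(O[Si](C(C)C)(C(C)C)C(C)C)cc1)C(O)c1ccc(O[Si](C(C)C)(C(C)C)C(C)C)cc1 | intermediate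
26 | bromo bis(acetate), C3 = S, C3' = R, C2 and C2' unassigned | Brc1cc(O[Si](C)(C)C(C)(C)C)cc(O[Si](C)(C)C(C)(C)C)c1[C@H](c1cc(O[Si](C)(C)C(C)(C)C)c(O[Si](C)(C)C(C)(C)C)c(c1)[C@@H](c1cc(O[Si](C)(C)C(C)(C)C)cc(O[Si](C)(C)C(C)(C)C)c1)C(OC(C)=O)c1ccc(O[Si](C(C)C)(C(C)C)C(C)C)cc1)C(OC(C)=O)c1ccc(O[Si](C(C)C)(C(C)C)C(C)C)cc1 | intermediate
27 | 4-(TBSO)styrene | C=Cc1ccc(O[Si](C)(C)C(C)(C)C)cc1 | starting material
28 | open-chain precursor: ninefold silylated (7 TBS, 2 TIPS) E-stilbene bis(carbinol acetate), C3 = S, C3' = R, C2 and C2' unassigned | CC(C)(C)[Si](C)(C)Oc1ccc(/C=C/c2cc(O[Si](C)(C)C(C)(C)C)cc(O[Si](C)(C)C(C)(C)C)c2[C@H](c2cc(O[Si](C)(C)C(C)(C)C)c(O[Si](C)(C)C(C)(C)C)c(c2)[C@@H](c2cc(O[Si](C)(C)C(C)(C)C)cc(O[Si](C)(C)C(C)(C)C)c2)C(OC(C)=O)c2ccc(O[Si](C(C)C)(C(C)C)C(C)C)cc2)C(OC(C)=O)c2ccc(O[Si](C(C)C)(C(C)C)C(C)C)cc2)cc1 | intermediate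
29 | heptaphenol bis(TIPS ether) bis(acetate) (drawn neutral), C3 = S, C3' = R | Oc1ccc(/C=C/c2cc(O)cc(O)c2[C@H](c2cc(O)c(O)c(c2)[C@@H](c2cc(O)cc(O)c2)C(OC(C)=O)c2ccc(O[Si](C(C)C)(C(C)C)C(C)C)cc2)C(OC(C)=O)c2ccc(O[Si](C(C)C)(C(C)C)C(C)C)cc2)cc1 | intermediate
30 | bis(para-quinone methide) (drawn neutral with both sites unmasked; the sites react independently), C3 = S, C3' = R | Oc1ccc(/C=C/c2cc(O)cc(O)c2[C@H](c2cc(O)c(O)c(c2)[C@@H](c2cc(O)cc(O)c2)C=C2C=CC(=O)C=C2)C=C2C=CC(=O)C=C2)cc1 | intermediate
31 | CNP0172909.1, (2S,3S,2'R,3'R) | Oc1ccc(/C=C/c2cc(O)cc3c2[C@H](c2cc(O)c4c(c2)[C@@H](c2cc(O)cc(O)c2)[C@H](c2ccc(O)cc2)O4)[C@@H](c2ccc(O)cc2)O3)cc1 | target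

## Step count and risks

Total step count: 17.

Longest linear sequence: 11 steps (6 → 8 → 9 → 10 → 11 → 16 → 18 → 19 → 25 → 26 → 28 → 31). The branch from 1 through steps 1, 2 and 5 has the same length.

**Step 17 (key step).**
- What may go wrong:
  - A quinone methide is released before its partner phenoxide is free.
  - Base-induced proton loss from C3 or C3' converts a quinone methide into an alkene.
  - The electron-rich stilbene attacks through carbon.
  - Intermolecular trapping, incomplete settling to trans, or air oxidation of the polyphenoxide occurs.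
- Fallback: it sets out from 28 and returns at 31. The nine silyl groups are removed without base by Et3N·3HF in THF/MeCN at rt, and the nonaphenol bis(acetate) F1 is isolated by a cold aqueous work-up. F1 is then dissolved at high dilution in CH2Cl2/hexafluoroisopropanol at 0 °C. There the acetates ionise to 4-hydroxybenzyl cations (O-protonated quinone methides), which the neutral ortho phenols capture.
- Why this differs: the anionic one-flask cascade is replaced by two operations with a solvolytic, base-free closure. No phenoxide or strong base is present, and the medium is too weakly acidic to protonate the stilbene.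

**Step 10.**
- What may go wrong: insertion of the doubly ortho-substituted nitroalkene is slow, so hydrolytic loss of boron from the valuable partner takes over. Facial selectivity may also erode.
- Fallback: it inverts the order of fragment union so that both arylations use a cheap boron partner in excess. It sets out from 6 (and uses 15 and 5) and returns at 16.
  - Silylation of 6 (TBSOTf, 2,6-lutidine) gives 5-bromo-2,3-bis(TBSO)benzaldehyde F2.
  - Miyaura borylation gives the formyl boronate F3.
  - F3 in excess is added to 15 with the rhodium/(R,R)-Ph-bod* catalyst to give the nitro aldehyde F4 (C3 = S).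
  - Henry condensation in neat nitromethane with NH4OAc gives the nitrostyrene F5. The hindered internal nitromethyl group cannot compete with the solvent, and re-silylation of the crude material repairs any loss of the ortho silyl group.
  - Arylation of F5 with 5 and (S,S)-Ph-bod* sets C3' and gives 16.

**Step 14.**
- What may go wrong:
  - One or both termini are over-reduced to the primary alcohol.
  - The hemiacetal collapses early, with enolisation.
  - Silyl migrates from the ortho phenol oxygen to the new alkoxide on warming.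
- Fallback: it sets out from 19 and returns at 25. Full reduction with excess i-Bu2AlH gives the configurationally stable diol F6. Dess–Martin periodinane in CH2Cl2 at 0 °C, a neutral oxidation suited to epimerisable aldehydes, gives 24. The crude 24 is filtered cold and treated at once at −78 °C with 22 in the presence of LaCl3·2LiCl, which suppresses enolisation, to give 25.

Further compounds
F1 | step 17 | nonaphenol bis(acetate), C3 = S, C3' = R, C2 and C2' unassigned | Oc1ccc(/C=C/c2cc(O)cc(O)c2[C@H](c2cc(O)c(O)c(c2)[C@@H](c2cc(O)cc(O)c2)C(OC(C)=O)c2ccc(O)cc2)C(OC(C)=O)c2ccc(O)cc2)cc1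
F2 | step 10 | 5-bromo-2,3-bis(TBSO)benzaldehyde | O=Cc1cc(Br)cc(O[Si](C)(C)C(C)(C)C)c1O[Si](C)(C)C(C)(C)C
F3 | step 10 | 5-(pinacolatoboryl)-2,3-bis(TBSO)benzaldehyde | O=Cc1cc(B2OC(C)(C)C(C)(C)O2)cc(O[Si](C)(C)C(C)(C)C)c1O[Si](C)(C)C(C)(C)C
F4 | step 10 | (S)-5-{1-[2-bromo-4,6-bis(TBSO)phenyl]-2-nitroethyl}-2,3-bis(TBSO)benzaldehyde | Brc1cc(O[Si](C)(C)C(C)(C)C)cc(O[Si](C)(C)C(C)(C)C)c1[C@H](c1cc(O[Si](C)(C)C(C)(C)C)c(O[Si](C)(C)C(C)(C)C)c(C=O)c1)C[N+](=O)[O-]
F5 | step 10 | (S)-nitroethane F4 with (E)-2-nitrovinyl in place of formyl | Brc1cc(O[Si](C)(C)C(C)(C)C)cc(O[Si](C)(C)C(C)(C)C)c1[C@H](c1cc(O[Si](C)(C)C(C)(C)C)c(O[Si](C)(C)C(C)(C)C)c(/C=C/[N+](=O)[O-])c1)C[N+](=O)[O-]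
F6 | step 14 | diol (both CO2Me of 19 reduced to CH2OH), C3 = S, C3' = R | Brc1cc(O[Si](C)(C)C(C)(C)C)cc(O[Si](C)(C)C(C)(C)C)c1[C@H](c1cc(O[Si](C)(C)C(C)(C)C)c(O[Si](C)(C)C(C)(C)C)c(c1)[C@@H](c1cc(O[Si](C)(C)C(C)(C)C)cc(O[Si](C)(C)C(C)(C)C)c1)CO)CO
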